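The benzo ring (C3a, C4, C5, C6, C7, C7a) holds its two bromines meta to each other at C4 and C6 and shares the C3a–C7a bond with the five-membered N1 ring. This pattern is cut into three alkynes: C7≡C7a as an N-tosyl ynamide, C3a≡C4 as a silylalkyne tied to N1 through C2–C3, and C5≡C6 as trimethylsilylacetylene. One ruthenium-catalysed cyclotrimerisation forms C3a–C7a, C4–C5 and C6–C7, closes both rings and leaves SiMe3 exactly where bromine must stand. After aromatisation and exchange of tosyl for methyl, all four bromines enter in the last step, at C–H (C2, C3) and at C–Si (C4, C6).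

Key step: step 5

Remark: the target is planar and has no stereogenic element, so no enantiomer has to be selected; the only stereodescriptor in the route, the E geometry of 7, is erased in step 4.

Step 1
Reactants: 1 4-(trimethylsilyl)but-3-yn-1-ol; 2 tert-butyl tosylcarbamate (N-Boc-p-toluenesulfonamide)
Product: 3 tert-butyl N-tosyl-N-[4-(trimethylsilyl)but-3-yn-1-yl]carbamate
Conditions: PPh3, DIAD, THF, 0 °C to rt
Reagents that add atoms: none
Why: Mitsunobu N-alkylation: the one acidic N–H of the Boc-sulfonamide displaces the phosphonium-activated primary alcohol (SN2) under neutral conditions, so double alkylation and base-induced elimination to the enyne cannot occur and the alkynylsilane is untouched.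

Step 2
Reactants: 3 tert-butyl N-tosyl-N-[4-(trimethylsilyl)but-3-yn-1-yl]carbamate
Product: 4 4-methyl-N-[4-(trimethylsilyl)but-3-yn-1-yl]benzenesulfonamide
Conditions: TFA, CH2Cl2, 0 °C to rt
Reagents that add atoms: none
Why: Acidolytic Boc cleavage (loss of the tert-butyl cation, then decarboxylation) is fast for an N-sulfonyl carbamate, and an alkynyl–SiMe3 bond is stable to TFA in CH2Cl2 at room temperature.

Step 3
Reactants: 4 4-methyl-N-[4-(trimethylsilyl)but-3-yn-1-yl]benzenesulfonamide; 5 trichloroethylene
Product: 7 (E)-N-(1,2-dichlorovinyl)-4-methyl-N-[4-(trimethylsilyl)but-3-yn-1-yl]benzenesulfonamide, via dichloroacetylene 6 (not isolated)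
Conditions: Cs2CO3, dry DMF, 4 Å MS, 50 °C
Reagents that add atoms: none
Why: Dehydrochlorination of 5 gives 6 in low stationary concentration, and anti addition of the caesium sulfonamide to it followed by protonation gives the E-1,2-dichloroenamide (the known trichloroethylene route to ynamide precursors), while dry DMF and molecular sieves guard the alkynylsilane.

Step 4
Reactants: 7 (E)-N-(1,2-dichlorovinyl)-4-methyl-N-[4-(trimethylsilyl)but-3-yn-1-yl]benzenesulfonamide
Product: 10 N-ethynyl-4-methyl-N-[4-(trimethylsilyl)but-3-yn-1-yl]benzenesulfonamide, via chloroynamide 8 (not isolated), via lithium acetylide 9 (not isolated)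
Conditions: PhLi (2.2 equiv), THF, −78 °C; then H2O
Reagents that add atoms: none
Why: Elimination and halogen–metal exchange: the first PhLi removes HCl to give 8, the second exchanges chlorine for lithium to give 9 and water protonates the acetylide, and at −78 °C neither the alkynyl C–Si bond nor the tosyl group is attacked.

Step 5
Reactants: 10 N-ethynyl-4-methyl-N-[4-(trimethylsilyl)but-3-yn-1-yl]benzenesulfonamide; 11 trimethylsilylacetylene
Product: 12 1-tosyl-4,6-bis(trimethylsilyl)indoline
Conditions: Cp*RuCl(cod) (5 mol %), 11 (5 equiv), ClCH2CH2Cl, Ar, rt to 40 °C, slow addition of 10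
Reagents that add atoms: none
Why: Cp*RuCl, freed from cod, binds both alkynes of 10 and couples them oxidatively (C3a–C7a) to a bicyclic ruthenacycle, and this intramolecular coupling across the three-atom tether N1–C2–C3 is the closure of the five-membered nitrogen ring. Alkyne 11 is then taken up at the unhindered Ru–C7 bond (C6–C7) and reductive elimination (C4–C5) closes the benzene ring, so that the step is overall a formal [2+2+2] cycloaddition. The closest known reaction types are the Cp*RuCl-catalysed meta-selective cyclotrimerisation of 1,6-diynes bearing one terminal substituent with terminal alkynes and the metal-catalysed cyclotrimerisation of N-sulfonyl ynamide diynes to 4,6-disubstituted indolines. No stereocentre is formed. The selectivity needed is meta over ortho orientation of 11, and it is secured by the SiMe3 group on C4, which together with the Cp* ligand forces the SiMe3 group of 11 to the remote position C6. Cross reaction is favoured over self-condensation of 10 by slow addition of 10 to an excess of 11, which trimerises only slowly on its own because of its bulk.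

Step 6
Reactants: 12 1-tosyl-4,6-bis(trimethylsilyl)indoline
Product: 13 1-tosyl-4,6-bis(trimethylsilyl)-1H-indole
Conditions: DDQ (1.5 equiv), toluene, 110 °C
Reagents that add atoms: none
Why: Quinone dehydrogenation (hydride abstraction, then proton loss) driven by formation of the aromatic pyrrole ring is established for N-sulfonylindolines, it is placed before any halogenation because the silylated arene is still electron-rich and because in the indoline N1 would steer an electrophile to C5 and C7, and aryl–SiMe3 bonds are inert to DDQ.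

Step 7
Reactants: 13 1-tosyl-4,6-bis(trimethylsilyl)-1H-indole
Product: 15 1-methyl-4,6-bis(trimethylsilyl)-1H-indole, via 4,6-bis(trimethylsilyl)-1H-indole 14 (not isolated)
Conditions: KOH, THF/H2O, cetyltrimethylammonium bromide (cat.), 65 °C; then MeI (3 equiv), rt
Reagents that add atoms: iodomethane, CI
Why: After aromatisation the sulfonamide is an activated N-sulfonylazole that hydroxide cleaves at sulfur under phase-transfer catalysis, and the indolide ion pair formed in the same two-phase mixture is methylated at N1 by MeI (SN2, phase-transfer N-alkylation of indoles), conditions under which unactivated aryl–SiMe3 bonds persist.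

Step 8
Reactants: 15 1-methyl-4,6-bis(trimethylsilyl)-1H-indole
Product: 17 2,3,4,6-tetrabromo-1-methyl-1H-indole, via 2,3-dibromo-1-methyl-4,6-bis(trimethylsilyl)-1H-indole 16 (not isolated)
Conditions: NBS (2.05 equiv), CH2Cl2–MeCN, −20 to 0 °C, dark; then Br2 (2.1 equiv), 2,6-di-tert-butylpyridine (0.2 equiv), 0 °C to rt; aq Na2S2O3
Reagents that add atoms: N-bromosuccinimide, O=C1CCC(=O)N1Br; bromine, BrBr
Why: Electrophilic aromatic substitution in two modes: NBS brominates the enamine-like C3 and then C2 of the N-methylindole without releasing acid, and Br2 then replaces both silyl groups by ipso-bromodesilylation, because attack at C4 and C6 gives arenium ions stabilised by the β-silicon effect and by N1 through C2=C3–C3a, C5 and C7 are shielded by their silyl and N-methyl neighbours, and peri strain between C3–Br and C4–SiMe3 speeds the exchange at C4.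

Compound list
1 | 4-(trimethylsilyl)but-3-yn-1-ol | C[Si](C)(C)C#CCCO | starting material
2 | tert-butyl tosylcarbamate | Cc1ccc(cc1)S(=O)(=O)NC(=O)OC(C)(C)C | starting material
3 | tert-butyl N-tosyl-N-[4-(trimethylsilyl)but-3-yn-1-yl]carbamate | Cc1ccc(cc1)S(=O)(=O)N(CCC#C[Si](C)(C)C)C(=O)OC(C)(C)C | intermediate
4 | 4-methyl-N-[4-(trimethylsilyl)but-3-yn-1-yl]benzenesulfonamide | Cc1ccc(cc1)S(=O)(=O)NCCC#C[Si](C)(C)C | intermediate
5 | trichloroethylene | ClC=C(Cl)Cl | starting material
6 | dichloroacetylene (not isolated) | ClC#CCl | intermediate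
7 | (E)-N-(1,2-dichlorovinyl)-4-methyl-N-[4-(trimethylsilyl)but-3-yn-1-yl]benzenesulfonamide | Cc1ccc(cc1)S(=O)(=O)N(CCC#C[Si](C)(C)C)/C(Cl)=C\Cl | intermediate
8 | N-(chloroethynyl)-4-methyl-N-[4-(trimethylsilyl)but-3-yn-1-yl]benzenesulfonamide (chloroynamide, not isolated) | Cc1ccc(cc1)S(=O)(=O)N(C#CCl)CCC#C[Si](C)(C)C | intermediate
9 | N-(lithioethynyl)-4-methyl-N-[4-(trimethylsilyl)but-3-yn-1-yl]benzenesulfonamide (lithium acetylide, not isolated) | Cc1ccc(cc1)S(=O)(=O)N(C#C[Li])CCC#C[Si](C)(C)C | intermediate
10 | N-ethynyl-4-methyl-N-[4-(trimethylsilyl)but-3-yn-1-yl]benzenesulfonamide | Cc1ccc(cc1)S(=O)(=O)N(C#C)CCC#C[Si](C)(C)C | intermediate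
11 | trimethylsilylacetylene | C#C[Si](C)(C)C | starting material
12 | 1-tosyl-4,6-bis(trimethylsilyl)indoline | Cc1ccc(cc1)S(=O)(=O)N1CCc2c1cc(cc2[Si](C)(C)C)[Si](C)(C)C | intermediate
13 | 1-tosyl-4,6-bis(trimethylsilyl)-1H-indole | Cc1ccc(cc1)S(=O)(=O)n1ccc2c1cc(cc2[Si](C)(C)C)[Si](C)(C)C | intermediate
14 | 4,6-bis(trimethylsilyl)-1H-indole (present as its potassium salt, not isolated) | C[Si](C)(C)c1cc2[nH]ccc2c(c1)[Si](C)(C)C | intermediate
15 | 1-methyl-4,6-bis(trimethylsilyl)-1H-indole | Cn1ccc2c1cc(cc2[Si](C)(C)C)[Si](C)(C)C | intermediate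
16 | 2,3-dibromo-1-methyl-4,6-bis(trimethylsilyl)-1H-indole (not isolated) | Cn1c(Br)c(Br)c2c1cc(cc2[Si](C)(C)C)[Si](C)(C)C | intermediate
17 | 2,3,4,6-tetrabromo-1-methyl-1H-indole | Cn1c(Br)c(Br)c2c(Br)cc(Br)cc21 | target

Total step count: 8. Longest linear sequence: 8 steps (1 → 3 → 4 → 7 → 10 → 12 → 13 → 15 → 17).

Steps most likely to fail

Risk 1 (step 5): the bulky silylalkyne may be taken up too slowly by the ruthenacycle, so that self-condensation of the diyne through its own terminal ynamide takes over, or the meta orientation may erode.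
- The fallback sets out from 10 and comes back at 17. It keeps the three-alkyne ring construction but removes the orientation problem.
- Cyclotrimerisation of 10 with acetylene gas (1 atm, RhCl(PPh3)3 or Cp*RuCl(cod)), a small partner without orientation, should give 1-tosyl-4-(trimethylsilyl)indoline F1.
- Sterically governed iridium-catalysed C–H borylation ([Ir(OMe)(cod)]2, dtbpy, B2pin2) addresses C6–H, the only arene C–H without an ortho neighbour. It should give 1-tosyl-6-(4,4,5,5-tetramethyl-1,3,2-dioxaborolan-2-yl)-4-(trimethylsilyl)indoline F2.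
- CuBr2 in aqueous methanol converts this into 6-bromo-1-tosyl-4-(trimethylsilyl)indoline F3.
- The operations of steps 6 to 8 then follow. DDQ gives 6-bromo-1-tosyl-4-(trimethylsilyl)-1H-indole F4, phase-transfer hydrolysis gives 6-bromo-4-(trimethylsilyl)-1H-indole F5, and MeI gives 6-bromo-1-methyl-4-(trimethylsilyl)-1H-indole F6. NBS (2 equiv) followed by Br2 (1 equiv) then gives 17.

Risk 2 (step 8): the strained C4 silyl group may be lost to a proton before bromine arrives, or C–H bromination at C5 or C7 of the electron-rich N-methylindole may compete with the slower second ipso exchange.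
- The fallback sets out from 13 and comes back at 17. It moves the silicon–bromine exchange to the weakly donating N-sulfonylindole, where no benzo C–H is activated enough to compete.
- Br2 (3.1 equiv) in CH2Cl2 at 0 °C should brominate C3 and exchange both silyl groups to give 3,4,6-tribromo-1-tosyl-1H-indole F7.
- Phase-transfer hydrolysis gives 3,4,6-tribromo-1H-indole F8, MeI gives 3,4,6-tribromo-1-methyl-1H-indole F9, and one equivalent of NBS brominates the remaining C2–H to reach 17.

Risk 3 (step 3): carbonate in warm DMF may cleave the alkynyl C–Si bond, since water can arise from the hydrogencarbonate formed, and this would erase the C4 placeholder.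
- The fallback sets out from 4 and comes back at 10. It builds the two ynamide carbons one at a time without carbonate.
- N-formylation (n-BuLi, then N-formylbenzotriazole, THF, −78 °C) gives N-formyl-4-methyl-N-[4-(trimethylsilyl)but-3-yn-1-yl]benzenesulfonamide F10.
- Wittig-type dichloromethylenation (PPh3, CCl4, THF, 60 °C) gives N-(2,2-dichlorovinyl)-4-methyl-N-[4-(trimethylsilyl)but-3-yn-1-yl]benzenesulfonamide F11.
- Corey–Fuchs-type treatment with n-BuLi (2.2 equiv, THF, −78 °C) and a water quench passes through 8 and 9 to 10.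

Further compounds
F1 | step 5 | 1-tosyl-4-(trimethylsilyl)indoline | Cc1ccc(cc1)S(=O)(=O)N1CCc2c1cccc2[Si](C)(C)C
F2 | step 5 | 1-tosyl-6-(4,4,5,5-tetramethyl-1,3,2-dioxaborolan-2-yl)-4-(trimethylsilyl)indoline | Cc1ccc(cc1)S(=O)(=O)N1CCc2c1cc(cc2[Si](C)(C)C)B1OC(C)(C)C(C)(C)O1
F3 | step 5 | 6-bromo-1-tosyl-4-(trimethylsilyl)indoline | Cc1ccc(cc1)S(=O)(=O)N1CCc2c1cc(Br)cc2[Si](C)(C)C
F4 | step 5 | 6-bromo-1-tosyl-4-(trimethylsilyl)-1H-indole | Cc1ccc(cc1)S(=O)(=O)n1ccc2c1cc(Br)cc2[Si](C)(C)C
F5 | step 5 | 6-bromo-4-(trimethylsilyl)-1H-indole | C[Si](C)(C)c1cc(Br)cc2[nH]ccc12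
F6 | step 5 | 6-bromo-1-methyl-4-(trimethylsilyl)-1H-indole | Cn1ccc2c1cc(Br)cc2[Si](C)(C)C
F7 | step 8 | 3,4,6-tribromo-1-tosyl-1H-indole | Cc1ccc(cc1)S(=O)(=O)n1cc(Br)c2c1cc(Br)cc2Br
F8 | step 8 | 3,4,6-tribromo-1H-indole | Brc1cc(Br)c2c(Br)c[nH]c2c1
F9 | step 8 | 3,4,6-tribromo-1-methyl-1H-indole | Cn1cc(Br)c2c(Br)cc(Br)cc21
F10 | step 3 | N-formyl-4-methyl-N-[4-(trimethylsilyl)but-3-yn-1-yl]benzenesulfonamide | Cc1ccc(cc1)S(=O)(=O)N(C=O)CCC#C[Si](C)(C)C
F11 | step 3 | N-(2,2-dichlorovinyl)-4-methyl-N-[4-(trimethylsilyl)but-3-yn-1-yl]benzenesulfonamide | Cc1ccc(cc1)S(=O)(=O)N(C=C(Cl)Cl)CCC#C[Si](C)(C)C
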